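The target is cut at the depside ester on the aryl–O side, giving a ring B aryl electrophile and a ring A keto acid, which is handled as its 3-propylisocoumarin. The key step exploits ring A C6–H, the only C–H ortho to the C1 carboxyl once O2 is benzylated: rhodium-catalysed, carboxylate-directed coupling of 2-(benzyloxy)-4-methoxybenzoic acid with a butanoyl sulfoxonium ylide forms the C6–CH2 bond and the lactone C–O bond in one operation. Hydroxide then reopens the lactone and the carboxylate is O-arylated by a ring B diaryliodonium salt, so the acid carbon is never activated beside its enolisable ketone; one hydrogenolysis frees phenol and acid.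

Key step: step 3

Assumption: ring A is the acyl ring carrying the 2-oxopentyl chain and ring B the pentylbenzoic acid ring (C1 = carboxyl-bearing carbon in each); the target has no stereocentre, so none has to be set.

Step 1
Reactants: 1 2-hydroxy-4-methoxybenzoic acid
Product: 3 2-(benzyloxy)-4-methoxybenzoic acid, via benzyl 2-(benzyloxy)-4-methoxybenzoate 2 (not isolated)
Conditions: BnBr (2.3 equiv), K2CO3, DMF, 60 °C; then NaOH, MeOH/H2O, 70 °C; HCl
Reagents that add atoms: benzyl bromide, BrCc1ccccc1
Why: Williamson O-alkylation of carboxylate and phenoxide is followed in the same flask by saponification of the benzyl ester, and the aryl benzyl ether is inert to hydroxide.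

Step 2
Reactants: 4 trimethylsulfoxonium iodide; 5 butanoyl chloride
Product: 7 1-(dimethyl-oxo-λ6-sulfanylidene)pentan-2-one, via dimethylsulfoxonium methylide 6 (not isolated)
Conditions: 4 (3 equiv), KOt-Bu (3 equiv), THF, reflux; then 5 (1 equiv), 0 °C to rt
Reagents that add atoms: none
Why: The methylide formed by deprotonation is C-acylated by the acid chloride (acylation of the Corey–Chaykovsky reagent), and a second equivalent of methylide removes the acidic α-proton to leave the stabilised β-keto sulfoxonium ylide.

Step 3
Reactants: 3 2-(benzyloxy)-4-methoxybenzoic acid; 7 1-(dimethyl-oxo-λ6-sulfanylidene)pentan-2-one (1.5 equiv)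
Product: 9 8-(benzyloxy)-6-methoxy-3-propyl-1H-isochromen-1-one, via 2-(benzyloxy)-4-methoxy-6-(2-oxopentyl)benzoic acid 8 (not isolated)
Conditions: [Cp*RhCl2]2 (4 mol%), AgSbF6 (16 mol%), NaOAc (1 equiv), (CF3)2CHOH, 80 °C, N2
Reagents that add atoms: none
Why: Acetate-assisted concerted metalation–deprotonation at the carboxylate-bound trivalent rhodium gives a five-membered rhodacycle at ring A C6; the ylide carbon then binds rhodium and loses dimethyl sulfoxide to give a rhodium carbene, migratory insertion forms the C6–CH2 bond, and protonolysis releases keto acid 8 with rhodium trivalent throughout, so no oxidant is needed. The closest known reaction type is the carboxylate-directed C–H acylmethylation and annulation of benzoic acids with sulfoxonium ylides under Cp*Rh or ruthenium–cymene catalysis to 3-substituted isocoumarins. The pyranone ring closes by 6-exo-trig addition of the carboxyl oxygen to the side-chain ketone followed by loss of water, driven in the acidic fluoroalcohol by formation of the conjugated lactone. No stereocentre is formed. The step needs site selectivity and single alkylation, and the substrate secures both: C2 carries the benzyloxy group, so C6–H is the only C–H ortho to the directing carboxylate, and the ether oxygens coordinate too weakly to steer rhodium to C3 or C5.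

Step 4
Reactants: 10 2-methoxy-6-methylbenzoic acid; 11 1-bromobutane
Product: 13 2-methoxy-6-pentylbenzoic acid, via lithium 2-(lithiomethyl)-6-methoxybenzoate 12 (not isolated)
Conditions: LiN(i-Pr)2 (2.3 equiv), THF, −78 to 0 °C; then 11, −78 °C to rt; HCl
Reagents that add atoms: none
Why: Two equivalents of amide base give the carboxylate and then the benzylic anion stabilised by the ortho carboxylate, which is alkylated by the primary bromide in an SN2 reaction (lateral lithiation–alkylation of an ortho-toluic acid).

Step 5
Reactants: 13 2-methoxy-6-pentylbenzoic acid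
Product: 14 3,5-dimethylbenzyl 2-methoxy-6-pentylbenzoate
Conditions: 3,5-dimethylbenzyl bromide, K2CO3, DMF, 40 °C
Reagents that add atoms: 3,5-dimethylbenzyl bromide, Cc1cc(C)cc(CBr)c1
Why: SN2 O-alkylation of the carboxylate avoids the hindered acyl carbon, and this benzyl-type ester is chosen because each of its aromatic C–H bonds lies between two substituents and is therefore inert in the sterically governed borylation of step 6, while it is still cleaved by hydrogenolysis.

Step 6
Reactants: 14 3,5-dimethylbenzyl 2-methoxy-6-pentylbenzoate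
Product: 16 3,5-dimethylbenzyl 4-iodo-2-methoxy-6-pentylbenzoate, via ring B pinacol boronate ester 15 (not isolated)
Conditions: B2pin2 (0.8 equiv), [Ir(OMe)(cod)]2 (1.5 mol%), 4,4'-di-tert-butyl-2,2'-bipyridine (3 mol%), THF, 80 °C; evaporate; then KI, CuI (10 mol%), 1,10-phenanthroline (20 mol%), MeOH/H2O, air, 80 °C
Reagents that add atoms: potassium iodide, [K+].[I-]
Why: Aromatic C–H borylation with this iridium–bipyridine catalyst is sterically controlled and selects ring B C4, the only C–H of 14 without an ortho substituent, and the crude boronate undergoes copper-catalysed aerobic iodo-deboronation (one-pot C–H borylation/halogenation).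

Step 7
Reactants: 16 3,5-dimethylbenzyl 4-iodo-2-methoxy-6-pentylbenzoate
Product: 18 [4-({(3,5-dimethylbenzyl)oxy}carbonyl)-3-methoxy-5-pentylphenyl](2,4,6-trimethoxyphenyl)iodonium 4-methylbenzenesulfonate, via ring B hydroxy(tosyloxy)iodane 17 (not isolated)
Conditions: mCPBA, TsOH·H2O, MeCN, 60 °C; then 1,3,5-trimethoxybenzene, rt; precipitation with Et2O
Reagents that add atoms: 1,3,5-trimethoxybenzene, COc1cc(OC)cc(OC)c1; 4-methylbenzenesulfonic acid monohydrate, Cc1ccc(S(=O)(=O)O)cc1.O
Why: The peracid oxidises the aryl iodide to the trivalent hydroxy(tosyloxy)iodane, which substitutes the highly nucleophilic trimethoxybenzene in an electrophilic aromatic substitution to give the unsymmetrical diaryliodonium tosylate (one-pot Koser-type diaryliodonium synthesis).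

Step 8
Reactants: 9 8-(benzyloxy)-6-methoxy-3-propyl-1H-isochromen-1-one
Product: 8 2-(benzyloxy)-4-methoxy-6-(2-oxopentyl)benzoic acid
Conditions: KOH (3 equiv), THF/H2O, 60 °C; then cold 1 M HCl to pH 3, extraction, no heating; used at once
Reagents that add atoms: potassium hydroxide, [K+].[OH-]
Why: Hydroxide adds to the lactone carbonyl and expels the enolate (saponification of an enol ester), which tautomerises to the ketone, and carboxylate formation makes the ring opening irreversible until the cold, brief acidification releases the keto acid.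

Step 9
Reactants: 8 2-(benzyloxy)-4-methoxy-6-(2-oxopentyl)benzoic acid; 18 [4-({(3,5-dimethylbenzyl)oxy}carbonyl)-3-methoxy-5-pentylphenyl](2,4,6-trimethoxyphenyl)iodonium 4-methylbenzenesulfonate
Product: 20 3,5-dimethylbenzyl 4-{[2-(benzyloxy)-4-methoxy-6-(2-oxopentyl)benzoyl]oxy}-2-methoxy-6-pentylbenzoate, via potassium 2-(benzyloxy)-4-methoxy-6-(2-oxopentyl)benzoate 19 (not isolated)
Conditions: KOt-Bu (1.0 equiv), toluene, rt; then 18 (1.2 equiv), 100 °C
Reagents that add atoms: none
Why: The carboxylate replaces tosylate at trivalent iodine and the aryl–oxygen bond forms by reductive coupling at iodine, with the electron-poorer ring B aryl (ester para to iodine) transferred and the electron-rich trimethoxyphenyl group left on iodine (metal-free O-arylation of carboxylates with diaryliodonium salts), so the acid carbon is never activated and cannot close onto the ketone.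

Step 10
Reactants: 20 3,5-dimethylbenzyl 4-{[2-(benzyloxy)-4-methoxy-6-(2-oxopentyl)benzoyl]oxy}-2-methoxy-6-pentylbenzoate
Product: 21 4-{[2-hydroxy-4-methoxy-6-(2-oxopentyl)benzoyl]oxy}-2-methoxy-6-pentylbenzoic acid
Conditions: H2 (1 atm), Pd/C (10 wt% Pd), EtOAc, rt
Reagents that add atoms: none
Why: Catalytic hydrogenolysis cleaves the benzylic C–O bonds of the aryl benzyl ether and of the 3,5-dimethylbenzyl ester under neutral conditions that should leave the aryl ester, the aliphatic ketone and the methyl ethers intact.

Compound list
1 | 2-hydroxy-4-methoxybenzoic acid | COc1ccc(C(=O)O)c(O)c1 | starting material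
2 | benzyl 2-(benzyloxy)-4-methoxybenzoate | COc1ccc(C(=O)OCc2ccccc2)c(OCc2ccccc2)c1 | intermediate
3 | 2-(benzyloxy)-4-methoxybenzoic acid | COc1ccc(C(=O)O)c(OCc2ccccc2)c1 | intermediate
4 | trimethylsulfoxonium iodide | C[S+](C)(C)=O.[I-] | starting material
5 | butanoyl chloride | CCCC(=O)Cl | starting material
6 | dimethylsulfoxonium methylide | C=S(C)(C)=O | intermediate
7 | 1-(dimethyl-oxo-λ6-sulfanylidene)pentan-2-one | CCCC(=O)C=S(C)(C)=O | intermediate
8 | 2-(benzyloxy)-4-methoxy-6-(2-oxopentyl)benzoic acid | CCCC(=O)Cc1cc(OC)cc(OCc2ccccc2)c1C(=O)O | intermediate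
9 | 8-(benzyloxy)-6-methoxy-3-propyl-1H-isochromen-1-one | CCCC1=Cc2cc(OC)cc(OCc3ccccc3)c2C(=O)O1 | intermediate
10 | 2-methoxy-6-methylbenzoic acid | COc1cccc(C)c1C(=O)O | starting material
11 | 1-bromobutane | CCCCBr | starting material
12 | lithium 2-(lithiomethyl)-6-methoxybenzoate (dianion of 10) | [Li+].[Li+].[CH2-]c1cccc(OC)c1C(=O)[O-] | intermediate
13 | 2-methoxy-6-pentylbenzoic acid | CCCCCc1cccc(OC)c1C(=O)O | intermediate
14 | 3,5-dimethylbenzyl 2-methoxy-6-pentylbenzoate | CCCCCc1cccc(OC)c1C(=O)OCc1cc(C)cc(C)c1 | intermediate
15 | 3,5-dimethylbenzyl 2-methoxy-6-pentyl-4-(4,4,5,5-tetramethyl-1,3,2-dioxaborolan-2-yl)benzoate | CCCCCc1cc(B2OC(C)(C)C(C)(C)O2)cc(OC)c1C(=O)OCc1cc(C)cc(C)c1 | intermediate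
16 | 3,5-dimethylbenzyl 4-iodo-2-methoxy-6-pentylbenzoate | CCCCCc1cc(I)cc(OC)c1C(=O)OCc1cc(C)cc(C)c1 | intermediate
17 | 3,5-dimethylbenzyl 4-[hydroxy(tosyloxy)-λ3-iodanyl]-2-methoxy-6-pentylbenzoate | CCCCCc1cc(I(O)OS(=O)(=O)c2ccc(C)cc2)cc(OC)c1C(=O)OCc1cc(C)cc(C)c1 | intermediate
18 | [4-({(3,5-dimethylbenzyl)oxy}carbonyl)-3-methoxy-5-pentylphenyl](2,4,6-trimethoxyphenyl)iodonium 4-methylbenzenesulfonate | CCCCCc1cc([I+]c2c(OC)cc(OC)cc2OC)cc(OC)c1C(=O)OCc1cc(C)cc(C)c1.Cc1ccc(S(=O)(=O)[O-])cc1 | intermediate
19 | potassium 2-(benzyloxy)-4-methoxy-6-(2-oxopentyl)benzoate | CCCC(=O)Cc1cc(OC)cc(OCc2ccccc2)c1C(=O)[O-].[K+] | intermediate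
20 | 3,5-dimethylbenzyl 4-{[2-(benzyloxy)-4-methoxy-6-(2-oxopentyl)benzoyl]oxy}-2-methoxy-6-pentylbenzoate | CCCCCc1cc(OC(=O)c2c(OCc3ccccc3)cc(OC)cc2CC(=O)CCC)cc(OC)c1C(=O)OCc1cc(C)cc(C)c1 | intermediate
21 | 4-{[2-hydroxy-4-methoxy-6-(2-oxopentyl)benzoyl]oxy}-2-methoxy-6-pentylbenzoic acid | CCCCCc1cc(OC(=O)c2c(O)cc(OC)cc2CC(=O)CCC)cc(OC)c1C(=O)O | target

Total step count: 10. Longest linear sequence: 6 steps (steps 4, 5, 6, 7, 9, 10, from 10 to 21); the ring A branch (steps 1, 3, 8, 9, 10) has 5.

Steps most likely to fail

Step 3. The ortho benzyloxy group may twist the carboxylate out of the ring plane and slow cyclometalation. Meanwhile the ylide can be used up by protonation and O-alkylation of the acid (an acyloxymethyl ketone ester) or by carbene dimerisation. Ring closure may also stop at the keto acid stage. The fallback is the classical lateral acylation of a toluate, with no C–H activation. It sets out from butanoyl chloride 5 and comes back to the route at 9. Purchased methyl 2-hydroxy-4-methoxy-6-methylbenzoate is O-benzylated (benzyl bromide, K2CO3, DMF) to methyl 2-(benzyloxy)-4-methoxy-6-methylbenzoate F1. Acid chloride 5 with N,O-dimethylhydroxylamine hydrochloride and K2CO3 in CH2Cl2/H2O should give N-methoxy-N-methylbutanamide F2. Deprotonation of F1 at the ring methyl group with LiN(i-Pr)2 in THF at −78 °C and acylation by F2 should give methyl 2-(benzyloxy)-4-methoxy-6-(2-oxopentyl)benzoate F3. With NaH in THF the enolate oxygen of F3 closes onto the ester with loss of methoxide to give isocoumarin 9, and the route resumes at step 8.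

Step 9. At 100 °C the side-chain ketone of the product may enolise and attack the new aryl ester through oxygen, expelling the ring B phenoxide and returning lactone 9. Alternatively the hindered carboxylate may couple so slowly that the iodonium salt decomposes first. The fallback replaces coupling at iodine by a room-temperature nickel-catalysed C–O cross-coupling. It sets out from ester 14 and acid 8 and comes back at 20. Boronate 15, made from 14 as in the first stage of step 6, is treated with CuBr2 in MeOH/H2O at 80 °C to give 3,5-dimethylbenzyl 4-bromo-2-methoxy-6-pentylbenzoate F4. F4 and 8 are then coupled with NiBr2(dme), 4,4'-di-tert-butyl-2,2'-bipyridine, Ir(ppy)3 as photosensitiser and N-tert-butylisopropylamine in DMF under blue light. This is the known photosensitised nickel esterification of carboxylic acids with aryl bromides bearing a para acceptor, and it should give 20 directly; the route resumes at step 10.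

Step 7. The trivalent iodine intermediate 17 is generated in warm sulfonic acid before the trap is added. It may attack the dimethylbenzyl ring of a second molecule, or the ester may be cleaved, so that clean capture by trimethoxybenzene fails. The fallback delivers ring B as a boron nucleophile to a ready-made trivalent iodine reagent, so ring B itself is never oxidised. It sets out from boronate 15, isolated after the borylation stage of step 6, and comes back at 20. NaIO4 and NH4OAc in acetone/H2O should give [4-({(3,5-dimethylbenzyl)oxy}carbonyl)-3-methoxy-5-pentylphenyl]boronic acid F5. Boron-to-iodine exchange with 1-(diacetoxyiodo)-4-methoxybenzene and BF3·OEt2 in CH2Cl2 at 0 °C should give [4-({(3,5-dimethylbenzyl)oxy}carbonyl)-3-methoxy-5-pentylphenyl](4-methoxyphenyl)iodonium tetrafluoroborate F6. F6 takes the place of 18 in step 9, the electron-rich anisyl group staying on iodine, and the route comes back at 20.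

Further compounds
F1 | step 3 | methyl 2-(benzyloxy)-4-methoxy-6-methylbenzoate | COC(=O)c1c(C)cc(OC)cc1OCc1ccccc1
F2 | step 3 | N-methoxy-N-methylbutanamide | CCCC(=O)N(C)OC
F3 | step 3 | methyl 2-(benzyloxy)-4-methoxy-6-(2-oxopentyl)benzoate | CCCC(=O)Cc1cc(OC)cc(OCc2ccccc2)c1C(=O)OC
F4 | step 9 | 3,5-dimethylbenzyl 4-bromo-2-methoxy-6-pentylbenzoate | CCCCCc1cc(Br)cc(OC)c1C(=O)OCc1cc(C)cc(C)c1
F5 | step 7 | [4-({(3,5-dimethylbenzyl)oxy}carbonyl)-3-methoxy-5-pentylphenyl]boronic acid | CCCCCc1cc(B(O)O)cc(OC)c1C(=O)OCc1cc(C)cc(C)c1
F6 | step 7 | [4-({(3,5-dimethylbenzyl)oxy}carbonyl)-3-methoxy-5-pentylphenyl](4-methoxyphenyl)iodonium tetrafluoroborate | CCCCCc1cc([I+]c2ccc(OC)cc2)cc(OC)c1C(=O)OCc1cc(C)cc(C)c1.F[B-](F)(F)F
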